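Early in Monday's flask, by 0.417 d, substrate reads 36.7 %, and at 5.00 d it reads 38.7 %: a difference of 2 percentage points against a scatter of 1 point. Target lies just as flat, so the plateau means of the readings can stand for 8.0 d.

| setting | Monday's | Sunday's | flask |
|---|---|---|---|
| substrate | 0.081 M | 0.16 M | 0.081 M |
| reagent | 0.0567 M | 0.0567 M | 0.0567 M |
| temperature | 80 °C | 86 °C | 80 °C |
| remark | the very flask that is asked about, followed so far | run made earlier |  |
| time |  |  | 8.0 d |

| run | time / d | target / % | substrate / % |
|---|---|---|---|
| Monday's | 0.417 | 27.9 | 36.7 |
| Monday's | 1.25 | 28.9 | 38.5 |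
| Monday's | 2.00 | 28.3 | 37.4 |
| Monday's | 3.00 | 28.4 | 37.9 |
| Monday's | 5.00 | 30.4 | 38.7 |
| Sunday's | 2.50 | 16.5 | 64.2 |
| Sunday's | 5.00 | 15.8 | 64.5 |
| Sunday's | 8.00 | 18.5 | 64.6 |
| Sunday's | 10.0 | 18.1 | 64.4 |
| Sunday's | 12.0 | 16.2 | 64.2 |

(scatter of a reading: 1 percentage point)

1. target, in percent of the substrate first charged, at 8.0 d
2. what to do for the largest gain in target; "none" if nothing gains more than 2 percentage points (dawn / summer / autumn / noon / none)
3. target present, with what was taken out counted in, in percent of the substrate first charged, after summer
4. target present, with what was taken out counted in, in percent of the substrate first charged, after noon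

- dawn: change nothing and wait 4.0 d more
- summer: at 8.0 d take out 90 % of the target then present, then wait 4.0 d
- autumn: at 8.0 d raise the temperature by 20 K, then wait 4.0 d
- noon: at 8.0 d add reagent, 50.0 % of the amount charged, then wait 4.0 d

- target taken out counts as made
- the numbers in the tables scatter with a standard deviation of 1 percentage point
- additions bring no volume worth counting

Monday's flask: target 28.8 %, substrate consumed 62.2 %

Sunday's flask: target 17.0 %, substrate consumed 35.6 %

The first way to target in Monday's flask is that plateau, 28.8 %. The second way counts from the charge. Sunday's flask consumes 0.0570 M of substrate, about the 0.0567 M of reagent charged, which marks reagent as the limiting reagent there, with one substrate taken per reagent. Carrying Sunday's yield per substrate consumed over to Monday's charges gives: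

47.8 % × 0.0567 M ÷ 0.081 M = 33.4 %

The two ways part by 4.6 points, more than the scatter. The count cheats: it implies 70.0 % of the substrate consumed, while Monday's readings show 62.2 %. Each reagent charged in Monday's flask took 88.8 % of a substrate. Sunday's yield on Monday's consumption still gives 29.7 %, and this check joins target from one flask to substrate from another. Monday's own yield is 46.3 %. The mean, 47.0 %, is the share, the part of consumed substrate that ends as target.

This reckoning commits to 28.8 % now. Flat readings look the same whether Monday's flask stopped for want of reagent or at an equilibrium, so they give no figure for summer. The reagent charged beyond the substrate consumed comes to 0.00635 M, and at the share that is worth 3.7 points, so this reckoning places target after summer between 28.8 % and 32.5 %. For noon: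

gain = share × worth of a reagent × reagent added ÷ substrate charged = 15 points

That puts target after noon at 43.8 %.

The forecast gives 29 %, noon, 31 % and 40 %; its figure after noon is lower than this reckoning's. Its ground: “about 47% of the consumed substrate becomes target in both runs”.

The flask gives 29.6 %, noon, 29.6 % and 44.5 %. Noon gains 15 points, and dawn, summer and autumn each 0 points.

    substrate ⇌ tight pair (K = 0.0170, k = 0.280 h⁻¹, Ea = 107 kJ mol⁻¹, ΔH = −40.0 kJ mol⁻¹)
    tight pair ⇌ loose pair (K = 1.50, k = 500 h⁻¹, Ea = 89.0 kJ mol⁻¹, ΔH = −14.0 kJ mol⁻¹)
    reagent + tight pair → target (k = 1300 M⁻¹ h⁻¹, Ea = 53.0 kJ mol⁻¹)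
    reagent + loose pair → isomer of the product (k = 990 M⁻¹ h⁻¹, Ea = 60.0 kJ mol⁻¹)
    2 reagent → self-condensation product (k = 1.20 M⁻¹ h⁻¹, Ea = 64.0 kJ mol⁻¹)
    (constants at 80 °C)

In the flask at 0.0649 d, reagent goes to isomer of the product 1.1 times as fast as to target, which gives target 48.5 % of those two products. At 8.0 d that flask holds 29.6 % target and 31.3 % isomer of the product, with 0 % reagent left, and the share gave noon 15 points against the 15 points it gains. In the neighbour with 0.14 M of reagent, 1.8 % of the substrate remains, so the share gives 46.2 % target, and that flask holds 49.5 %.

All runs are calculated with constants of no real substance; noise was put on by code.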